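**Strategy.** The target is disconnected at C9–C11, the bond between the side chain and the vinylic carbon C9 of the tetrasubstituted C8=C9 alkene in ring B. C9 sits between quaternary C10 and C8, so a C9 enolate is regiodefined and can be kept as a C9 enol triflate. The key step is a B-alkyl Suzuki–Miyaura coupling: the 9-BBN adduct of (Z)-3-methylpenta-2,4-dien-1-ol is joined to the bicyclic triflate that already carries the 6β-acetate and the free 7α-hydroxyl, giving the target directly without protecting groups. The triflate comes from (+)-sclareolide; C6 is set by hydride reduction of an enedione, C7 by α-face epoxidation.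

Key step: step 11

Remark: labdane numbering is used throughout (ring A = C1–C5, C10; ring B = C5–C10; methyls on C4 (two), C8 and C10); β is the face of the C10 methyl, α the opposite face.

Step 1
Reactants: 1 (+)-sclareolide
Product: 3 9(11)-dehydrosclareolide, via 11α-(phenylselanyl)sclareolide 2 (not isolated)
Conditions: LDA, THF, −78 °C; PhSeBr; then 30% H2O2, pyridine, CH2Cl2, 0 °C → rt
Reagents that add atoms: none
Why: Selenenylation of the lactone enolate should occur anti to the axial β-methyls on C8 and C10, placing Se cis to H-9, so selenoxide syn-elimination (Reich/Grieco) can give only the C9=C11 butenolide.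

Step 2
Reactants: 3 9(11)-dehydrosclareolide
Product: 4 8α-(2-oxoacetoxy)-11-nordriman-9-one
Conditions: O3, CH2Cl2, −78 °C; then Me2S, −78 °C → rt; used crude
Reagents that add atoms: ozone, [O-][O+]=O
Why: Ozonolysis cleaves the only C=C bond; C9 becomes the ketone and C11 leaves the carbon skeleton as the aldehyde of a glyoxylate ester still bound to O-8.

Step 3
Reactants: 4 8α-(2-oxoacetoxy)-11-nordriman-9-one
Product: 5 11-nordriman-9-one (equatorial 8α-methyl epimer drawn)
Conditions: SmI2 (excess), THF/MeOH, −78 °C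
Reagents that add atoms: none
Why: SmI2 reduction of an α-acyloxy ketone (ketyl, loss of the C8 carboxylate, protonation of the samarium enolate); the C8 epimer ratio does not matter because C8 becomes sp2 in step 4.

Step 4
Reactants: 5 11-nordriman-9-one
Product: 6 11-nordrim-7-en-9-one
Conditions: IBX, DMSO/fluorobenzene, 70 °C
Reagents that add atoms: none
Why: IBX dehydrogenation of a ketone whose only α-hydrogen is H-8 (C10 is quaternary), so unsaturation can only enter between C7 and C8, giving the conjugated 8-methyl enone.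

Step 5
Reactants: 6 11-nordrim-7-en-9-one
Product: 7 11-nordrim-7-ene-6,9-dione
Conditions: Pd(OH)2/C (cat.), t-BuOOH, K2CO3, CH2Cl2, rt
Reagents that add atoms: tert-butyl hydroperoxide, CC(C)(C)OO
Why: Corey–Yu allylic oxidation of the γ-methylene (C6) of an enone to the enedione, the same change that converts 2,6,6-trimethylcyclohexenone into ketoisophorone; C5 is epimerisable here, but the trans-fused decalin should be the stable isomer.

Step 6
Reactants: 7 11-nordrim-7-ene-6,9-dione
Product: 8 6β-hydroxy-11-nordrim-7-en-9-one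
Conditions: NaBH4, CeCl3·7H2O, MeOH, −78 °C
Reagents that add atoms: none
Why: Luche 1,2-reduction; C9=O is shielded by quaternary C10 and the C8 methyl (ketoisophorone is likewise reduced at its unhindered carbonyl), and hydride should attack C6 from the α-face because the β-face is blocked by the syn-axial methyls on C4 and C10, setting the 6β-hydroxyl.

Step 7
Reactants: 8 6β-hydroxy-11-nordrim-7-en-9-one
Product: 9 6β-acetoxy-11-nordrim-7-en-9-one
Conditions: Ac2O, Et3N, DMAP (cat.), CH2Cl2, rt
Reagents that add atoms: acetic anhydride, CC(=O)OC(C)=O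
Why: DMAP-catalysed acylation of the only hydroxyl present, so the acetate is placed on O-6 before O-7 exists.

Step 8
Reactants: 9 6β-acetoxy-11-nordrim-7-en-9-one
Product: 10 6β-acetoxy-7α,8α-epoxy-11-nordriman-9-one
Conditions: t-BuOOH, DBU, CH2Cl2, 0 °C → rt
Reagents that add atoms: tert-butyl hydroperoxide, CC(C)(C)OO
Why: Weitz–Scheffer epoxidation; t-BuOO− should add to C7 anti to the axial 6β-acetoxy group and the enolate closes on the same α-face, fixing the C7–O bond α (the later 7α-OH), while the non-aqueous base spares the acetate.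

Step 9
Reactants: 10 6β-acetoxy-7α,8α-epoxy-11-nordriman-9-one
Product: 12 6β-acetoxy-7α-hydroxy-11-nordrim-8-en-9-yl triflate, via samarium enolate 11 (not isolated)
Conditions: SmI2 (2.5 equiv), THF, −78 °C; then HMPA, Comins' reagent, −78 → 0 °C; aq. NH4Cl
Reagents that add atoms: Comins' reagent [N-(5-chloropyridin-2-yl)-N-(trifluoromethylsulfonyl)trifluoromethanesulfonamide], FC(F)(F)S(=O)(=O)N(c1ccc(Cl)cn1)S(=O)(=O)C(F)(F)F
Why: Proposed new method: SmI2 transfers an electron to the C9 ketone, the ketyl opens the adjacent C8–O bond of the epoxide, and a second electron gives the samarium(III) C8=C9 enolate together with the C7 alkoxide, whose 7α configuration is that of the epoxide; the enolate oxygen is then sulfonylated by the N-triflimide, the closest known reactions being the SmI2 reduction of α,β-epoxy ketones to β-hydroxy ketones and the triflation of enolates generated by dissolving-metal or hydride conjugate reduction, and no base is present that could deprotonate the acetate or open a second enolisation path.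

Step 10
Reactants: 13 (Z)-3-methylpent-2-en-4-yn-1-ol
Product: 14 (Z)-3-methylpenta-2,4-dien-1-ol
Conditions: H2 (1 atm), Lindlar catalyst, quinoline, Et2O, 0 °C; used as a solution
Reagents that add atoms: none
Why: Lindlar semihydrogenation of the terminal alkyne to a vinyl group; the trisubstituted (Z)-alkene should be neither reduced nor isomerised.

Step 11
Reactants: 12 6β-acetoxy-7α-hydroxy-11-nordrim-8-en-9-yl triflate, 14 (Z)-3-methylpenta-2,4-dien-1-ol
Product: 16 6β-acetoxy-labda-8,13(Z)-diene-7α,15-diol (CNP0183298.2), via bis-9-BBN adduct 15 (not isolated)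
Conditions: 14, 9-BBN-H (2.2 equiv), THF, 0 °C → rt; then 12, Pd(dppf)Cl2 (10 mol %), AsPh3, Cs2CO3, DMF/H2O, 50 °C
Reagents that add atoms: none
Why: 9-BBN should add anti-Markovnikov to the monosubstituted vinyl group of 14 only (the trisubstituted alkene is too hindered), after the hydroxyl is tied up as its borinate, giving the primary alkylborane 15. Pd(0) inserts into the C9–OTf bond of 12, base-activated 15 transfers its primary alkyl group to palladium, and reductive elimination forms the C9–C11 σ-bond; this is the B-alkyl Suzuki–Miyaura coupling of an enol triflate with the boron partner made in situ from a 1,3-diene. No ring is closed and no stereocentre is formed: C5, C6, C7 and C10 are spectators and the Z geometry of C13=C14 is carried over from 14. The step needs coupling at a vinylic carbon flanked by quaternary C10 and the C8 methyl to outrun β-hydride elimination and protodeboronation of the alkyl group; the wide-bite-angle dppf ligand with AsPh3 and aqueous Cs2CO3 is chosen for that, and an unbranched CH2 terminus is the least demanding sp3 partner. The free 7α- and 15-hydroxyls and the hindered 6β-acetate should tolerate the mild base.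

**Compound list**

1 | (+)-sclareolide, (3aR,5aS,9aS,9bR)-3a,6,6,9a-tetramethyldecahydronaphtho[2,1-b]furan-2(1H)-one | C1C[C@@]3(C)OC(=O)C[C@@H]3[C@@]2(C)CCCC(C)(C)[C@H]12 | starting material
2 | 11α-(phenylselanyl)sclareolide (Se cis to H-9) | C1C[C@@]3(C)OC(=O)[C@@H]([Se]c4ccccc4)[C@@H]3[C@@]2(C)CCCC(C)(C)[C@H]12 | intermediate
3 | 9(11)-dehydrosclareolide (butenolide, C9=C11) | C1C[C@@]3(C)OC(=O)C=C3[C@@]2(C)CCCC(C)(C)[C@H]12 | intermediate
4 | 8α-(2-oxoacetoxy)-11-nordriman-9-one (8β-methyl, glyoxylate ester on O-8) | C1C[C@@](C)(OC(=O)C=O)C(=O)[C@@]2(C)CCCC(C)(C)[C@H]12 | intermediate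
5 | 11-nordriman-9-one, 8α-methyl (8β-H) epimer | C1C[C@@H](C)C(=O)[C@@]2(C)CCCC(C)(C)[C@H]12 | intermediate
6 | 11-nordrim-7-en-9-one (5α-H, 10β-methyl) | C1C=C(C)C(=O)[C@@]2(C)CCCC(C)(C)[C@H]12 | intermediate
7 | 11-nordrim-7-ene-6,9-dione | O=C1C=C(C)C(=O)[C@@]2(C)CCCC(C)(C)[C@H]12 | intermediate
8 | 6β-hydroxy-11-nordrim-7-en-9-one | O[C@@H]1C=C(C)C(=O)[C@@]2(C)CCCC(C)(C)[C@H]12 | intermediate
9 | 6β-acetoxy-11-nordrim-7-en-9-one | CC(=O)O[C@@H]1C=C(C)C(=O)[C@@]2(C)CCCC(C)(C)[C@H]12 | intermediate
10 | 6β-acetoxy-7α,8α-epoxy-11-nordriman-9-one | CC(=O)O[C@@H]1[C@H]3O[C@@]3(C)C(=O)[C@@]2(C)CCCC(C)(C)[C@H]12 | intermediate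
11 | bis(diiodosamarium) C8=C9 enolate / C7α alkoxide of the opened epoxy ketone | CC(=O)O[C@@H]1[C@@H](O[Sm](I)I)C(C)=C(O[Sm](I)I)[C@@]2(C)CCCC(C)(C)[C@H]12 | intermediate
12 | 6β-acetoxy-7α-hydroxy-11-nordrim-8-en-9-yl trifluoromethanesulfonate | CC(=O)O[C@@H]1[C@@H](O)C(C)=C(OS(=O)(=O)C(F)(F)F)[C@@]2(C)CCCC(C)(C)[C@H]12 | intermediate
13 | (Z)-3-methylpent-2-en-4-yn-1-ol | C#C/C(C)=C\CO | starting material
14 | (Z)-3-methylpenta-2,4-dien-1-ol | C=C/C(C)=C\CO | intermediate
15 | (Z)-5-(9-borabicyclo[3.3.1]nonan-9-yl)-3-methylpent-2-en-1-yl 9-BBN borinate | C(C/C(C)=C\COB1C2CCCC1CCC2)B3C4CCCC3CCC4 | intermediate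
16 | 6β-acetoxy-labda-8,13(Z)-diene-7α,15-diol (CNP0183298.2) | CC(=O)O[C@@H]1[C@@H](O)C(C)=C(CC/C(C)=C\CO)[C@@]2(C)CCCC(C)(C)[C@H]12 | target

**Total step count:** 11. **Longest linear sequence:** 10 (steps 1–9, then step 11).

**Steps most likely to fail**

1. Step 9 (proposed new method). The hindered samarium enolate may be sulfonylated too slowly and be protonated on work-up to the aldol, or the C7 alkoxide may be sulfonylated as well. The fallback sets out from 10 and comes back at 12, with known reactions only. SmI2 in THF/MeOH at −90 °C should give the aldol 6β-acetoxy-7α-hydroxy-11-nordriman-9-one F1. TESOTf/2,6-lutidine protects it as the 7-O-triethylsilyl ether F2. Tf2O with 2,6-di-tert-butyl-4-methylpyridine in CH2Cl2 converts the ketone into 6β-acetoxy-7α-(triethylsilyloxy)-11-nordrim-8-en-9-yl triflate F3; the O-triflyl oxocarbenium ion can lose only H-8, and no enolate is formed that could involve the acetate. HF·pyridine then removes the silyl group to give 12.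

2. Step 11 (key step). Oxidative addition and transmetalation at the doubly flanked C9 may be slow, so that the alkylborane is lost by protodeboronation or β-hydride elimination before coupling. The fallback sets out from 12 and the commercial enynol 13 and comes back at 16. Sonogashira coupling (Pd(PPh3)2Cl2, CuI, i-Pr2NH, DMF, rt → 40 °C) uses a linear sp carbon, the least hindered partner possible, and should give 6β-acetoxy-labda-8,13(Z)-dien-11-yne-7α,15-diol F4. Diimide (2-nitrobenzenesulfonyl hydrazide, Et3N, CH2Cl2) should then reduce C11≡C12 through 6β-acetoxy-labda-8,11(Z),13(Z)-triene-7α,15-diol F5 to the CH2–CH2 link of 16, the tetra- and trisubstituted alkenes reacting much more slowly. This fallback forms the same C9–C11 bond in its coupling step.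

3. Step 5. The radical allylic oxidation may stall, attack the C8 methyl, or epimerise C5 under the basic conditions. The fallback sets out from 6 and comes back at 7. LDA/TMSCl (γ-deprotonation at C6 is the only one possible) should give 9-(trimethylsilyloxy)-11-nordrima-6,8-diene F6. Buffered mCPBA (vinylogous Rubottom oxidation) gives 6α-hydroxy-11-nordrim-7-en-9-one F7; any 6β epimer formed is 8 itself. Dess–Martin periodinane oxidises F7 to 7.

**Further compounds**

F1 | step 9 | 6β-acetoxy-7α-hydroxy-11-nordriman-9-one (8α-methyl epimer drawn) | CC(=O)O[C@@H]1[C@@H](O)[C@@H](C)C(=O)[C@@]2(C)CCCC(C)(C)[C@H]12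
F2 | step 9 | 6β-acetoxy-7α-(triethylsilyloxy)-11-nordriman-9-one | CC(=O)O[C@@H]1[C@@H](O[Si](CC)(CC)CC)[C@@H](C)C(=O)[C@@]2(C)CCCC(C)(C)[C@H]12
F3 | step 9 | 6β-acetoxy-7α-(triethylsilyloxy)-11-nordrim-8-en-9-yl trifluoromethanesulfonate | CC(=O)O[C@@H]1[C@@H](O[Si](CC)(CC)CC)C(C)=C(OS(=O)(=O)C(F)(F)F)[C@@]2(C)CCCC(C)(C)[C@H]12
F4 | step 11 | 6β-acetoxy-labda-8,13(Z)-dien-11-yne-7α,15-diol | CC(=O)O[C@@H]1[C@@H](O)C(C)=C(C#C/C(C)=C\CO)[C@@]2(C)CCCC(C)(C)[C@H]12
F5 | step 11 | 6β-acetoxy-labda-8,11(Z),13(Z)-triene-7α,15-diol | CC(=O)O[C@@H]1[C@@H](O)C(C)=C(/C=C\C(C)=C/CO)[C@@]2(C)CCCC(C)(C)[C@H]12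
F6 | step 5 | 9-(trimethylsilyloxy)-11-nordrima-6,8-diene | C1=CC(C)=C(O[Si](C)(C)C)[C@@]2(C)CCCC(C)(C)[C@H]12
F7 | step 5 | 6α-hydroxy-11-nordrim-7-en-9-one | O[C@H]1C=C(C)C(=O)[C@@]2(C)CCCC(C)(C)[C@H]12
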